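A direct plan would join the two chromene halves by a crossed Claisen condensation of the dianion of eupatoriochromene A1 with methyl 2,2-dimethyl-2H-chromene-6-carboxylate A2.
A1 would come from resorcinol by acid-catalysed prenyl annulation to 2,2-dimethylchroman-7-ol A3, C6 acetylation to the acetylchroman A4 and dehydrogenation.
Its weakest steps would be:
- the prenyl annulation of resorcinol, because the product phenol would be as nucleophilic as resorcinol, so bis-annulation would have to be held back with excess resorcinol;
- the dehydrogenation of the chroman, because it would only correct an oxidation level, on a chelated and deactivated phenol, and would add a step without adding skeleton;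
- the dianion Claisen condensation, because it would need more than three equivalents of strong base on a sluggish electron-rich ester, and the product would cyclodehydrate to a flavone under acid.

The new route disconnects the C(=O)–CH2 bond on the phenolic side into a formyl C–H bond and an acyl carbene. The key step is a Rh(III)-catalysed, hydroxyl-directed acylmethylation of 7-hydroxy-2,2-dimethyl-2H-chromene-6-carbaldehyde with the sulfoxonium ylide of the other chromene. It exploits the C7–OH/C6–C=O pair of the hydroxylated chromene, which steers the metal, so the halves are joined without enolate, strong base or protecting group. Both pyran rings are made directly at the chromene level from salicylaldehyde units (O1–C2 and C3–C4 bonds). In symmetric 4,6-dihydroxyisophthalaldehyde one such unit becomes the pyran and the other the ketone, so the linear fusion is inherent. No resorcinol annulation, dehydrogenation or Claisen condensation remains.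

Key step: step 4

Assumption: the target has no stereocentre, so no stereocontrol is needed. It is drawn as the diketone but should exist largely as the chelated enol. 4,6-Dihydroxyisophthalaldehyde is taken to be commercially available.

**Route**

Step 1
Reactants: 1 ethyl 3-formyl-4-hydroxybenzoate; 2 (2-methylprop-1-en-1-yl)boronic acid (1.3 equiv)
Product: 5 ethyl 2,2-dimethyl-2H-chromene-6-carboxylate, via aminophenol 3 (not isolated), via quinone methide 4 (not isolated)
Conditions: Bn2NH (20 mol %), dioxane, 90 °C
Reagents that add atoms: (2-methylprop-1-en-1-yl)boronic acid, CC(C)=CB(O)O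
Why: Petasis borono-Mannich reaction of the salicylaldehyde gives aminophenol 3, which should lose the amine on heating to the o-quinone methide 4; oxa-6π electrocyclisation then closes the pyran (C3–C4 and O1–C2 bonds), the amine turns over, and the ester is inert.

Step 2
Reactants: 5 ethyl 2,2-dimethyl-2H-chromene-6-carboxylate; 6 trimethylsulfoxonium iodide (3 equiv)
Product: 7 2-[dimethyl(oxo)-λ6-sulfanylidene]-1-(2,2-dimethyl-2H-chromen-6-yl)ethan-1-one
Conditions: Me3S(O)I, KOtBu (3 equiv), THF, reflux; then 5, reflux
Reagents that add atoms: trimethylsulfoxonium iodide, C[S+](C)(C)=O.[I-]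
Why: Acylation of dimethylsulfoxonium methylide by the ester (Corey–Chaykovsky ylide acylation) should give the stabilised β-keto sulfoxonium ylide; excess ylide acts as the base, and the chromene olefin is inert to these basic conditions.

Step 3
Reactants: 8 4,6-dihydroxyisophthalaldehyde (2 equiv); 2 (2-methylprop-1-en-1-yl)boronic acid (1 equiv)
Product: 11 7-hydroxy-2,2-dimethyl-2H-chromene-6-carbaldehyde, via aminophenol 9 (not isolated), via quinone methide 10 (not isolated)
Conditions: Bn2NH (20 mol %), dioxane, 90 °C; excess 8 recovered
Reagents that add atoms: (2-methylprop-1-en-1-yl)boronic acid, CC(C)=CB(O)O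
Why: The same Petasis borono-Mannich/oxa-6π annulation on one of the two equivalent salicylaldehyde units; either formyl group gives the same product, so the linear 6-formyl-7-hydroxy pattern follows from the symmetry of 8, and the limiting boronic acid should hold back the second annulation.

Step 4
Reactants: 11 7-hydroxy-2,2-dimethyl-2H-chromene-6-carbaldehyde (1.2 equiv); 7 2-[dimethyl(oxo)-λ6-sulfanylidene]-1-(2,2-dimethyl-2H-chromen-6-yl)ethan-1-one
Product: 12 glyinflanin D, 1-(7-hydroxy-2,2-dimethyl-2H-chromen-6-yl)-3-(2,2-dimethyl-2H-chromen-6-yl)propane-1,3-dione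
Conditions: [Cp*RhCl2]2 (2.5 mol %), AgSbF6 (10 mol %), NaOAc (1 equiv), DCE, 50 °C, Ar; pH 6 buffer work-up
Reagents that add atoms: none
Why: The C7 phenoxide binds Cp*Rh(III) and directs acetate-assisted cleavage of the adjacent formyl C–H bond to a five-membered acyl rhodacycle; the ylide carbon of 7 then coordinates, dimethyl sulfoxide leaves to give a rhodium carbene, migratory insertion of the acyl group forms the new C(=O)–CH bond, and protonation releases the 1,3-diketone and the catalyst. The closest known reaction type is the Cp*Rh(III)- or Cp*Ir(III)-catalysed coupling of salicylaldehydes with aroyl sulfoxonium ylides, in which this diketone is the primary product before acid-promoted cyclodehydration to a flavone. No ring is closed and no stereocentre is formed. The step needs chemoselectivity for the open diketone over the flavone, and site selectivity for the formyl C–H bond over aryl C–H bonds and the two chromene olefins; acid-free, acetate-buffered conditions at moderate temperature should hold the product as the chelated enol, the formyl C–H is the only bond that can form the five-membered chelate with the phenoxide, and the cis-disubstituted olefins next to a quaternary carbon are poor partners for insertion. A slight excess of 11 should prevent a second acylmethylation of the product.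

**Compound list**
1 | ethyl 3-formyl-4-hydroxybenzoate | CCOC(=O)c1ccc(O)c(C=O)c1 | starting material
2 | (2-methylprop-1-en-1-yl)boronic acid | CC(C)=CB(O)O | starting material
3 | ethyl 3-[1-(dibenzylamino)-3-methylbut-2-en-1-yl]-4-hydroxybenzoate (racemic) | CCOC(=O)c1ccc(O)c(c1)C(C=C(C)C)N(Cc1ccccc1)Cc1ccccc1 | intermediate (not isolated)
4 | ethyl 3-(3-methylbut-2-en-1-ylidene)-4-oxocyclohexa-1,5-diene-1-carboxylate (o-quinone methide) | CCOC(=O)C1=CC(=CC=C(C)C)C(=O)C=C1 | intermediate (not isolated)
5 | ethyl 2,2-dimethyl-2H-chromene-6-carboxylate | CCOC(=O)c1ccc2OC(C)(C)C=Cc2c1 | intermediate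
6 | trimethylsulfoxonium iodide | C[S+](C)(C)=O.[I-] | starting material
7 | 2-[dimethyl(oxo)-λ6-sulfanylidene]-1-(2,2-dimethyl-2H-chromen-6-yl)ethan-1-one | CC1(C)C=Cc2cc(ccc2O1)C(=O)C=S(C)(C)=O | intermediate
8 | 4,6-dihydroxyisophthalaldehyde | O=Cc1cc(C=O)c(O)cc1O | starting material
9 | 5-[1-(dibenzylamino)-3-methylbut-2-en-1-yl]-2,4-dihydroxybenzaldehyde (racemic) | O=Cc1cc(C(C=C(C)C)N(Cc2ccccc2)Cc2ccccc2)c(O)cc1O | intermediate (not isolated)
10 | 6-hydroxy-3-(3-methylbut-2-en-1-ylidene)-4-oxocyclohexa-1,5-diene-1-carbaldehyde (o-quinone methide) | O=CC1=CC(=CC=C(C)C)C(=O)C=C1O | intermediate (not isolated)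
11 | 7-hydroxy-2,2-dimethyl-2H-chromene-6-carbaldehyde | CC1(C)C=Cc2cc(C=O)c(O)cc2O1 | intermediate
12 | glyinflanin D (achiral) | CC1(C)C=Cc2cc(C(=O)CC(=O)c3cc4c(cc3O)OC(C)(C)C=C4)ccc2O1 | target

**Summary**
Total steps: 4. Longest linear sequence: 3 (steps 1, 2 and 4); step 3 is a one-step branch.

Steps most likely to fail:

- Step 4. The diketone may cyclodehydrate on the Lewis-acidic metal before it is released, or the chelating enolate of the product may sequester the catalyst and stall turnover. Fallback: setting out from 11 and 7, the same coupling would be driven on purpose through the cyclodehydration (added pivalic acid, 100 °C) to the flavone 8,8-dimethyl-2-(2,2-dimethyl-2H-chromen-6-yl)-4H,8H-pyrano[3,2-g]chromen-4-one F1, a robust compound in which phenol and diketone are masked. Hydroxide-mediated opening of its pyranone ring (KOH, aqueous pyridine, 50 °C; cold NH4Cl quench) would then return to the route at 12.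

- Step 3. The mono-annulated product is itself a salicylaldehyde, so over-annulation to the bis-pyran and a statistical product distribution may erode the desymmetrisation of 8. Fallback: setting out from 2, the same annulation would be run on unsymmetrical, commercially available 5-bromo-2,4-dihydroxybenzaldehyde F2, which has a single salicylaldehyde unit, to give 6-bromo-2,2-dimethyl-2H-chromen-7-ol F3. Bromine–lithium exchange on the lithium phenoxide of F3 (n-BuLi, 2.2 equiv, THF, −78 °C) and quench with DMF, then aqueous NH4Cl, would return to the route at 11.

- Step 1. Transfer of the β,β-disubstituted alkenyl group from boron to the iminium ion, or loss of the amine from the adduct, may be slow and leave the sequence at the aminophenol stage. Fallback: setting out from 1, addition of 2-methylprop-1-enylmagnesium bromide (2.2 equiv, THF, −78 °C; aqueous NH4Cl quench) would give ethyl 4-hydroxy-3-(1-hydroxy-3-methylbut-2-en-1-yl)benzoate F4; the phenoxide formed first shields the para ester. Thermal dehydration of this o-hydroxybenzyl alcohol F4 (toluene, 100 °C, cat. PPTS) would pass through 4 and return to the route at 5.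

**Further compounds**
F1 | step 4 | 8,8-dimethyl-2-(2,2-dimethyl-2H-chromen-6-yl)-4H,8H-pyrano[3,2-g]chromen-4-one | CC1(C)C=Cc2cc(ccc2O1)C1=CC(=O)c2cc3C=CC(C)(C)Oc3cc2O1
F2 | step 3 | 5-bromo-2,4-dihydroxybenzaldehyde | O=Cc1cc(Br)c(O)cc1O
F3 | step 3 | 6-bromo-2,2-dimethyl-2H-chromen-7-ol | CC1(C)C=Cc2cc(Br)c(O)cc2O1
F4 | step 1 | ethyl 4-hydroxy-3-(1-hydroxy-3-methylbut-2-en-1-yl)benzoate (racemic) | CCOC(=O)c1ccc(O)c(c1)C(O)C=C(C)C
A1 | direct plan | 1-(7-hydroxy-2,2-dimethyl-2H-chromen-6-yl)ethan-1-one (eupatoriochromene) | CC(=O)c1cc2c(cc1O)OC(C)(C)C=C2
A2 | direct plan | methyl 2,2-dimethyl-2H-chromene-6-carboxylate | COC(=O)c1ccc2OC(C)(C)C=Cc2c1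
A3 | direct plan | 2,2-dimethylchroman-7-ol | CC1(C)CCc2ccc(O)cc2O1
A4 | direct plan | 1-(7-hydroxy-2,2-dimethylchroman-6-yl)ethan-1-one | CC(=O)c1cc2c(cc1O)OC(C)(C)CC2
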